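**Plan** (flavanone numbering: O1, C2, C3, C4, C4a, C5–C8, C8a; ring A = benzo ring, ring B = trimethoxyphenyl, ring C = pyranone)

1. Retrosynthesis: the O5–Si bond is cut last; then ring C is opened at O1–C2 and C4–C4a together, giving the ring-A phenol 7 and the cinnamoyl chloride 11 (C2–C3–C4 plus ring B). Phenol 7 goes back to 5-methoxyresorcinol by cutting the C8–prenyl bond; 11 goes back to 2,4,6-trimethoxybenzaldehyde and malonic acid (C2=C3).
2. Forward: ring A is decorated first (steps 1–4) and the C3 unit is made separately (steps 5–6). Ring C arises last, in step 7: C-acylation at C4a gives the biogenetic 2'-hydroxychalcone, which closes by addition of O1 to C2. Step 8 frees 5-OH.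
3. Enabling feature: C4a is the only open carbon ortho to O1–H (C8 carries the prenyl group) and lies ortho/para to O1, O5 and O7 of the phloroglucinol-type ring A, so a magnesium phenolate delivers the acyl group there. This puts O1–H next to the C2=C3–C4=O enone, as in the chalcone that chalcone isomerase closes in the biosynthesis.
4. Stereochemistry: C2 (S) is the only stereocentre. It is set in the ring closure of step 7 by a bifunctional cinchona thiourea (catalyst control), and only a buffered desilylation follows.

Key step: step 7

Assumption: the quinidine-derived thiourea is taken to give the 2S product (if a first run shows the opposite sense, the quinine-derived pseudo-enantiomer is used), and the two stages of step 7 are run as one telescoped operation without isolating the chalcone.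

**Route**

Step 1
Reactants: 1 5-methoxyresorcinol (5-methoxybenzene-1,3-diol)
Product: 2 3-methoxy-5-[(triisopropylsilyl)oxy]phenol
Conditions: TIPSCl (1.0 equiv), imidazole, DMF, 0 °C → rt
Reagents that add atoms: triisopropylsilyl chloride, CC(C)[Si](Cl)(C(C)C)C(C)C
Why: Imidazole-promoted O-silylation; the two OH groups of 1 are equivalent, so one equivalent of silyl chloride should give mainly the mono-ether, with diol and bis-ether separable and recyclable.

Step 2
Reactants: 2 3-methoxy-5-[(triisopropylsilyl)oxy]phenol
Product: 3 triisopropyl[3-methoxy-5-(methoxymethoxy)phenoxy]silane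
Conditions: MOMCl, i-Pr2NEt, CH2Cl2, 0 °C → rt
Reagents that add atoms: chloromethyl methyl ether, COCCl
Why: O-alkylation of the remaining phenol installs the MOM acetal that later directs metalation to the carbon between it and the OMe group.

Step 3
Reactants: 3 triisopropyl[3-methoxy-5-(methoxymethoxy)phenoxy]silane; 4 prenyl bromide (1-bromo-3-methylbut-2-ene)
Product: 6 triisopropyl[3-methoxy-5-(methoxymethoxy)-4-(3-methylbut-2-en-1-yl)phenoxy]silane, via aryllithium 5 (not isolated)
Conditions: n-BuLi, THF, 0 °C; CuBr·SMe2 (10 mol %), 4, −78 °C → rt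
Reagents that add atoms: none
Why: Directed ortho-metalation should occur at the carbon flanked by the two coordinating groups OMOM and OMe (the bulky OSi(i-Pr)3 group does not direct), and copper-catalysed allylic substitution at the primary carbon of 4 installs the linear prenyl group.

Step 4
Reactants: 6 triisopropyl[3-methoxy-5-(methoxymethoxy)-4-(3-methylbut-2-en-1-yl)phenoxy]silane
Product: 7 3-methoxy-2-(3-methylbut-2-en-1-yl)-5-[(triisopropylsilyl)oxy]phenol
Conditions: HCl (cat.), MeOH, rt
Reagents that add atoms: none
Why: Acid-catalysed acetal exchange with methanol removes the MOM group, while the aryl silyl ether and the trisubstituted alkene should survive dilute acid at room temperature for the short time needed.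

Step 5
Reactants: 8 2,4,6-trimethoxybenzaldehyde; 9 malonic acid
Product: 10 (E)-3-(2,4,6-trimethoxyphenyl)prop-2-enoic acid
Conditions: pyridine, piperidine (cat.), 100 °C
Reagents that add atoms: none
Why: Knoevenagel–Doebner condensation with loss of CO2 gives the E-cinnamic acid.

Step 6
Reactants: 10 (E)-3-(2,4,6-trimethoxyphenyl)prop-2-enoic acid
Product: 11 (E)-3-(2,4,6-trimethoxyphenyl)prop-2-enoyl chloride
Conditions: (COCl)2, DMF (cat.), CH2Cl2, 0 °C → rt; evaporated and used crude
Reagents that add atoms: oxalyl chloride, O=C(Cl)C(=O)Cl
Why: Vilsmeier-type activation converts the acid into the acid chloride under conditions that leave the aryl methyl ethers and the alkene untouched.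

Step 7
Reactants: 7 3-methoxy-2-(3-methylbut-2-en-1-yl)-5-[(triisopropylsilyl)oxy]phenol; 11 (E)-3-(2,4,6-trimethoxyphenyl)prop-2-enoyl chloride
Product: 14 (S)-7-methoxy-8-(3-methylbut-2-en-1-yl)-2-(2,4,6-trimethoxyphenyl)-5-[(triisopropylsilyl)oxy]chroman-4-one, via bromomagnesium phenolate 12 (not isolated), via 2'-hydroxychalcone 13 (not isolated)
Conditions: EtMgBr (1.0 equiv), Et2O → toluene, 0 °C; 11, i-Pr2NEt (proton shuttle), toluene, 0 °C → rt; aq. NH4Cl wash, dry, solution used as such; then epi-quinidine-derived 3,5-(CF3)2C6H3-thiourea (10 mol %), toluene, −20 °C → rt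
Reagents that add atoms: none
Why: The bromomagnesium phenolate 12 binds the acid chloride at magnesium and delivers the acyl group to the ortho carbon (metal-template ortho-C-acylation of a phenolate, a chelation-controlled Friedel–Crafts acylation); rearomatisation gives the magnesium chelate of chalcone 13, which the NH4Cl wash sets free. The site is fixed by the substrate: of the two carbons ortho to O1 only C4a is open (C8 carries the prenyl group), C4a is ortho/para to all three ring oxygens, the para carbon C6 is not reached by the template, and the electron-rich 2,4,6-trimethoxyphenyl group makes the β-carbon of 11 a poor acceptor, so C-alkylation there should not compete. In the second stage the cinchona thiourea acts like chalcone isomerase: the quinuclidine nitrogen takes the proton of O1–H, the thiourea hydrogen-bonds the C4 carbonyl, and the phenoxide adds to C2 in a 6-endo-trig oxa-Michael closure of the pyranone ring (closest known reaction type: bifunctional amine–thiourea-catalysed asymmetric oxa-Michael cyclisation of 2'-hydroxychalcones and of phenols onto tethered enones). The single new stereocentre C2 is set under catalyst control by the enone face that the bound phenoxide reaches, and any Z-chalcone should funnel into the same product because the conjugate addition is reversible until the enolate is protonated. The step needs C- over O-acylation (template, non-polar solvent), one enantioface at C2 (catalyst) and no later ring opening (the 5-OSi and 8-prenyl groups flank the acyl group and disfavour the planar chalcone; weak base, low temperature).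

Step 8
Reactants: 14 (S)-7-methoxy-8-(3-methylbut-2-en-1-yl)-2-(2,4,6-trimethoxyphenyl)-5-[(triisopropylsilyl)oxy]chroman-4-one
Product: 15 (S)-5-hydroxy-7-methoxy-8-(3-methylbut-2-en-1-yl)-2-(2,4,6-trimethoxyphenyl)chroman-4-one
Conditions: TBAF, AcOH (1:1), THF, 0 °C
Reagents that add atoms: none
Why: Fluoride cleaves the aryl O–Si bond, and the acetic acid buffer protonates the phenoxide at once so that no base-induced retro-oxa-Michael opening can racemise C2.

**Compound list**

1 | 5-methoxyresorcinol | COc1cc(O)cc(O)c1 | starting material
2 | 3-methoxy-5-[(triisopropylsilyl)oxy]phenol | COc1cc(O)cc(O[Si](C(C)C)(C(C)C)C(C)C)c1 | intermediate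
3 | triisopropyl[3-methoxy-5-(methoxymethoxy)phenoxy]silane | COCOc1cc(OC)cc(O[Si](C(C)C)(C(C)C)C(C)C)c1 | intermediate
4 | prenyl bromide (1-bromo-3-methylbut-2-ene) | CC(C)=CCBr | starting material
5 | aryllithium, Li on the carbon between OMOM and OMe of 3 (not isolated) | [Li]c1c(OC)cc(O[Si](C(C)C)(C(C)C)C(C)C)cc1OCOC | intermediate
6 | triisopropyl[3-methoxy-5-(methoxymethoxy)-4-(3-methylbut-2-en-1-yl)phenoxy]silane | COCOc1cc(O[Si](C(C)C)(C(C)C)C(C)C)cc(OC)c1CC=C(C)C | intermediate
7 | 3-methoxy-2-(3-methylbut-2-en-1-yl)-5-[(triisopropylsilyl)oxy]phenol | Oc1cc(O[Si](C(C)C)(C(C)C)C(C)C)cc(OC)c1CC=C(C)C | intermediate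
8 | 2,4,6-trimethoxybenzaldehyde | COc1cc(OC)c(C=O)c(OC)c1 | starting material
9 | malonic acid | OC(=O)CC(=O)O | starting material
10 | (E)-3-(2,4,6-trimethoxyphenyl)prop-2-enoic acid | COc1cc(OC)c(/C=C/C(=O)O)c(OC)c1 | intermediate
11 | (E)-3-(2,4,6-trimethoxyphenyl)prop-2-enoyl chloride | COc1cc(OC)c(/C=C/C(=O)Cl)c(OC)c1 | intermediate
12 | bromomagnesium phenolate of 7 (not isolated) | Br[Mg]Oc1cc(O[Si](C(C)C)(C(C)C)C(C)C)cc(OC)c1CC=C(C)C | intermediate
13 | (E)-1-[2-hydroxy-4-methoxy-3-(3-methylbut-2-en-1-yl)-6-(triisopropylsilyloxy)phenyl]-3-(2,4,6-trimethoxyphenyl)prop-2-en-1-one (not isolated) | COc1cc(OC)c(/C=C/C(=O)c2c(O)c(CC=C(C)C)c(OC)cc2O[Si](C(C)C)(C(C)C)C(C)C)c(OC)c1 | intermediate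
14 | (S)-7-methoxy-8-(3-methylbut-2-en-1-yl)-2-(2,4,6-trimethoxyphenyl)-5-[(triisopropylsilyl)oxy]chroman-4-one | COc1cc(OC)c([C@@H]2CC(=O)c3c(O[Si](C(C)C)(C(C)C)C(C)C)cc(OC)c(CC=C(C)C)c3O2)c(OC)c1 | intermediate
15 | (S)-5-hydroxy-7-methoxy-8-(3-methylbut-2-en-1-yl)-2-(2,4,6-trimethoxyphenyl)chroman-4-one | COc1cc(OC)c([C@@H]2CC(=O)c3c(O)cc(OC)c(CC=C(C)C)c3O2)c(OC)c1 | target

**Totals**

Total steps: 8. Longest linear sequence: 6 steps (1, 2, 3, 4, 7, 8).

**Steps most likely to fail**

Step 7. The main risk is low facial selectivity or slow closure of the electron-rich, hindered enone, with erosion through reversible ring opening. The fallback sets out from chalcone 13, which is then isolated after the first stage. Closure with NaOAc in EtOH at reflux should give the racemic flavanone F1. Kinetic resolution by asymmetric transfer hydrogenation follows ([Cp*RhCl(TsDPEN)], enantiomer chosen to reduce the 2R ketone; HCO2H/Et3N, EtOAc, rt, run to just beyond half conversion). This should leave the 2S ketone and convert the 2R enantiomer into the cis-(2R,4R)-flavan-4-ol F2, which is removed by chromatography. The fallback returns to the route at 14.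

Step 3. The risk is SN2′ attack (reverse prenyl) or homocoupling when aryllithium 5 is alkylated. The fallback sets out from 3: the same aryllithium 5 is trapped with allyl bromide, which has no regiochemical ambiguity, to give the allyl arene F3. Cross-metathesis with 2-methylbut-2-ene (Grubbs II, CH2Cl2, 40 °C) then turns allyl into prenyl and returns to the route at 6.

Step 4. The risk is acid-promoted addition of the freed phenol to the prenyl double bond (chroman formation) or loss of the silyl ether. The fallback sets out from 2 and avoids the acetal altogether. Pd(0)-catalysed O-alkylation with tert-butyl 2-methylbut-3-en-2-yl carbonate (Pd(PPh3)4, THF, 0 °C) should give the 1,1-dimethylallyl aryl ether F4. Aromatic Claisen rearrangement (toluene, 110 °C) should then move the group, as a linear prenyl unit, to the carbon between O and OMe, since the OSi-flanked ortho carbon is shielded. The fallback returns to the route at 7.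

**Further compounds**

F1 | step 7 | racemic 7-methoxy-8-(3-methylbut-2-en-1-yl)-2-(2,4,6-trimethoxyphenyl)-5-[(triisopropylsilyl)oxy]chroman-4-one | COc1cc(OC)c(C2CC(=O)c3c(O[Si](C(C)C)(C(C)C)C(C)C)cc(OC)c(CC=C(C)C)c3O2)c(OC)c1
F2 | step 7 | (2R,4R)-7-methoxy-8-(3-methylbut-2-en-1-yl)-2-(2,4,6-trimethoxyphenyl)-5-[(triisopropylsilyl)oxy]chroman-4-ol | COc1cc(OC)c([C@H]2C[C@@H](O)c3c(O[Si](C(C)C)(C(C)C)C(C)C)cc(OC)c(CC=C(C)C)c3O2)c(OC)c1
F3 | step 3 | triisopropyl[3-methoxy-5-(methoxymethoxy)-4-(prop-2-en-1-yl)phenoxy]silane | COCOc1cc(O[Si](C(C)C)(C(C)C)C(C)C)cc(OC)c1CC=C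
F4 | step 4 | triisopropyl{3-methoxy-5-[(2-methylbut-3-en-2-yl)oxy]phenoxy}silane | C=CC(C)(C)Oc1cc(OC)cc(O[Si](C(C)C)(C(C)C)C(C)C)c1
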